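**Strategy.** The flavan ring C is cut at C2–C3: the segment O1–C2(aryl)–C3(OH) is treated as a hidden enol ether, in the manner of a glycal. Ring-closing metathesis of an aryl vinyl ether with a propenyl group on C4 forms the C2=C3 bond and closes ring C as a 4-(flavonol-5-yl)-4H-chromene. The precursor is an acyclic aryl vinyl ether whose C4 centre comes from (R)-but-3-yn-2-ol by Mitsunobu inversion and chirality transfer in an aromatic Claisen rearrangement onto the only free ortho carbon of ring A. The pseudoaxial C4 flavonol then steers epoxidation to the opposite face, and syn arylation of the epoxide places ring B cis to the 3-OH.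

Key step: step 9

Assumption: gossypetin, (R)-but-3-yn-2-ol, 2,3-bis(benzyloxy)benzaldehyde and 4-bromo-1,2-bis(benzyloxy)benzene are purchased; flavan numbering (O1, C2, C3, C4; rings A, B, C) is used for the upper unit, Bn = benzyl, and "Flv" in names means the 3,7,8-tris(benzyloxy)-2-[3,4-bis(benzyloxy)phenyl]-4-oxo-4H-chromen-5-yl group.

**Step 1**
Reactants: 1 gossypetin (3,5,7,8,3′,4′-hexahydroxyflavone)
Product: 2 3,7,8-tris(benzyloxy)-2-[3,4-bis(benzyloxy)phenyl]-5-hydroxy-4H-chromen-4-one (Flv-OH)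
Conditions: BnBr (5.2 equiv), K2CO3, DMF, 25 → 45 °C
Reagents that add atoms: benzyl bromide, BrCc1ccccc1
Why: Williamson O-benzylation, in which the 5-OH, hydrogen-bonded to the C4 carbonyl, is the least reactive phenol and should stay free when the benzyl bromide is limited to the other five.

**Step 2**
Reactants: 2 Flv-OH
Product: 3 Flv trifluoromethanesulfonate (5-triflate)
Conditions: Tf2O, pyridine, CH2Cl2, 0 °C
Reagents that add atoms: trifluoromethanesulfonic anhydride, FC(F)(F)S(=O)(=O)OS(=O)(=O)C(F)(F)F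
Why: O-sulfonylation of the chelated phenol gives the aryl triflate as the cross-coupling handle at C5 of the flavonol.

**Step 3**
Reactants: 4 (R)-but-3-yn-2-ol
Product: 5 (R,E)-4-(4,4,5,5-tetramethyl-1,3,2-dioxaborolan-2-yl)but-3-en-2-ol
Conditions: B2pin2, CuCl (5 mol %), Xantphos, NaOtBu (10 mol %), MeOH (2 equiv), THF, rt
Reagents that add atoms: bis(pinacolato)diboron, CC1(C)OB(B2OC(C)(C)C(C)(C)O2)OC1(C)C
Why: copper-catalysed formal hydroboration (syn borylcupration of the terminal alkyne, then protonation by methanol) should give the (E)-β-boryl allylic alcohol, the carbinol centre coming unchanged from the chiral pool.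

**Step 4**
Reactants: 3 Flv triflate; 5 (R,E)-alkenylboronate
Product: 6 Flv–CH=CH–CH(OH)CH3, (1E,3R)-3-hydroxybut-1-en-1-yl at C5 of the flavonol
Conditions: PdCl2(dppf) (5 mol %), K3PO4, 1,4-dioxane/H2O, 80 °C
Reagents that add atoms: none
Why: Suzuki–Miyaura coupling of an aryl triflate with an alkenylboronate proceeds with retention of the E geometry and tolerates the free alcohol and the flavonol carbonyl.

**Step 5**
Reactants: 7 2,3-bis(benzyloxy)benzaldehyde
Product: 9 2,3-bis(benzyloxy)phenol, via aryl formate 8 (not isolated)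
Conditions: mCPBA, CH2Cl2, rt; then K2CO3, MeOH, rt
Reagents that add atoms: 3-chloroperoxybenzoic acid, OOC(=O)c1cccc(Cl)c1
Why: Baeyer–Villiger (Dakin-type) oxidation with migration of the electron-rich aryl group, followed by methanolysis of the formate, turns ArCHO into ArOH.

**Step 6**
Reactants: 6 (R)-allylic alcohol; 9 2,3-bis(benzyloxy)phenol
Product: 10 Flv–CH=CH–CH(CH3)–O–[2,3-bis(benzyloxy)phenyl], (1E,3S) aryl ether
Conditions: PPh3, DIAD, toluene, 0 °C → rt
Reagents that add atoms: none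
Why: Mitsunobu etherification, in which SN2 displacement of the oxyphosphonium by the phenoxide inverts the carbinol centre from (R) to (S).

**Step 7**
Reactants: 10 (S)-aryl allyl ether
Product: 11 5-{(1S,2E)-1-[3,4-bis(benzyloxy)-2-hydroxyphenyl]but-2-en-1-yl} flavonol pentabenzyl ether (ring-A phenol with the future C4 centre)
Conditions: 1,2-dichlorobenzene, BHT (cat.), 170 °C, sealed tube
Reagents that add atoms: none
Why: aromatic Claisen rearrangement, a suprafacial [3,3] shift through a chair-like transition state with the methyl group pseudo-equatorial, transfers the (S)-C–O centre into the (S)-diarylmethine (future C4), gives the E-propenyl group and can only go to the single free ortho carbon before tautomerisation restores the phenol.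

**Step 8**
Reactants: 11 ring-A phenol
Product: 12 aryl vinyl ether of 11, 5-{(1S,2E)-1-[3,4-bis(benzyloxy)-2-(vinyloxy)phenyl]but-2-en-1-yl} flavonol pentabenzyl ether
Conditions: 2,4,6-trivinylcyclotriboroxane–pyridine complex, Cu(OAc)2 (20 mol %), pyridine, 4 Å MS, CH2Cl2, O2 (1 atm), rt
Reagents that add atoms: 2,4,6-trivinylcyclotriboroxane–pyridine complex, C=CB1OB(C=C)OB(C=C)O1.c1ccncc1
Why: copper-mediated Chan–Lam-type O-vinylation of the phenol under neutral conditions leaves the base- and hydride-sensitive diarylmethine allyl unit alone.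

**Step 9**
Reactants: 12 aryl vinyl ether
Product: 13 5-[(4S)-7,8-bis(benzyloxy)-4H-chromen-4-yl] flavonol pentabenzyl ether
Conditions: second-generation Grubbs catalyst (5 mol %), 1,4-benzoquinone (10 mol %), toluene, 70 °C
Reagents that add atoms: none
Why: Ring-closing olefin metathesis: the ruthenium alkylidene exchanges onto the propenyl group, then adds across the tethered aryl vinyl ether in a [2+2]/retro-[2+2] sequence that forms C2=C3 and expels propene. The closest known reaction is the ring-closing metathesis of 2-allylaryl vinyl ethers to 4H-chromenes. Ring C (O1–C2=C3–C4–C4a–C8a) is closed as a six-membered cyclic enol ether by alkene–alkene metathesis, the only ring size the tether allows. No stereocenter is formed; C4, set in step 7, is not touched and, being pseudoaxial in the boat-like 4H-chromene, later directs step 11. The step needs cyclisation to win over arrest as a ruthenium alkoxycarbene and over migration of the new double bond into conjugation with the C4 aryl groups; loading at the propenyl terminus and 1,4-benzoquinone as hydride scavenger should secure this.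

**Step 10**
Reactants: 14 4-bromo-1,2-bis(benzyloxy)benzene
Product: 16 [3,4-bis(benzyloxy)phenyl]zinc chloride, via aryllithium 15 (not isolated)
Conditions: n-BuLi (1.0 equiv), THF, −78 °C; then ZnCl2 (1.0 equiv), −78 °C → rt; THF replaced by toluene/n-Bu2O, used as a solution
Reagents that add atoms: zinc chloride, Cl[Zn]Cl
Why: bromine–lithium exchange followed by transmetalation with one equivalent of ZnCl2 gives the monoarylzinc chloride, a Lewis-acidic aryl donor that does not add to the flavonol ketone.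

**Step 11**
Reactants: 13 4H-chromene; 16 arylzinc chloride
Product: 18 5-{(2R,3R,4S)-7,8-bis(benzyloxy)-2-[3,4-bis(benzyloxy)phenyl]-3-hydroxychroman-4-yl} flavonol pentabenzyl ether (nona-O-benzyl target), via epoxide 17 (not isolated)
Conditions: DMDO, acetone/CH2Cl2, −40 → 0 °C, evaporate; then 16 (3 equiv), toluene/n-Bu2O, 0 °C → rt; aq. NH4Cl
Reagents that add atoms: dimethyldioxirane, CC1(C)OO1
Why: Prilezhaev-type epoxidation of the electron-rich enol ether from the face opposite the pseudoaxial C4 flavonol sets C3, and the arylzinc chloride then opens the epoxy acetal at C2 as a Lewis acid with internal aryl delivery from the zinc held on the C3 oxygen (syn opening, as known for 1,2-anhydro sugars with arylzinc reagents), which sets C2 cis to the 3-OH and trans to C4.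

**Step 12**
Reactants: 18 nona-O-benzyl target
Product: 19 2-(3,4-dihydroxyphenyl)-5-[(2R,3R,4S)-2-(3,4-dihydroxyphenyl)-3,7,8-trihydroxychroman-4-yl]-3,7,8-trihydroxy-4H-chromen-4-one (target)
Conditions: H2 (1 atm), Pd(OH)2/C, THF/MeOH, rt, degassed work-up
Reagents that add atoms: none
Why: catalytic hydrogenolysis should remove the nine benzyl ethers while the tetrasubstituted flavonol double bond, the cyclic C2–O1 ether and the three stereocenters stay intact.

**Compound list**

1 | gossypetin | O=c1c(O)c(-c2ccc(O)c(O)c2)oc2c(O)c(O)cc(O)c12 | starting material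
2 | 3,7,8-tris(benzyloxy)-2-[3,4-bis(benzyloxy)phenyl]-5-hydroxy-4H-chromen-4-one | O=c1c(OCc5ccccc5)c(-c2ccc(OCc5ccccc5)c(OCc5ccccc5)c2)oc2c(OCc5ccccc5)c(OCc5ccccc5)cc(O)c12 | intermediate
3 | Flv trifluoromethanesulfonate | O=c1c(OCc5ccccc5)c(-c2ccc(OCc5ccccc5)c(OCc5ccccc5)c2)oc2c(OCc5ccccc5)c(OCc5ccccc5)cc(OS(=O)(=O)C(F)(F)F)c12 | intermediate
4 | (R)-but-3-yn-2-ol | C[C@@H](O)C#C | starting material
5 | (R,E)-4-(4,4,5,5-tetramethyl-1,3,2-dioxaborolan-2-yl)but-3-en-2-ol | C[C@@H](O)/C=C/B1OC(C)(C)C(C)(C)O1 | intermediate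
6 | 5-[(1E,3R)-3-hydroxybut-1-en-1-yl] flavonol pentabenzyl ether | O=c1c(OCc5ccccc5)c(-c2ccc(OCc5ccccc5)c(OCc5ccccc5)c2)oc2c(OCc5ccccc5)c(OCc5ccccc5)cc(/C=C/[C@@H](C)O)c12 | intermediate
7 | 2,3-bis(benzyloxy)benzaldehyde | O=Cc1cccc(OCc2ccccc2)c1OCc1ccccc1 | starting material
8 | 2,3-bis(benzyloxy)phenyl formate | O=COc1cccc(OCc2ccccc2)c1OCc1ccccc1 | intermediate (not isolated)
9 | 2,3-bis(benzyloxy)phenol | Oc1cccc(OCc2ccccc2)c1OCc1ccccc1 | intermediate
10 | 5-{(1E,3S)-3-[2,3-bis(benzyloxy)phenoxy]but-1-en-1-yl} flavonol pentabenzyl ether | O=c1c(OCc5ccccc5)c(-c2ccc(OCc5ccccc5)c(OCc5ccccc5)c2)oc2c(OCc5ccccc5)c(OCc5ccccc5)cc(/C=C/[C@H](C)Oc3cccc(OCc5ccccc5)c3OCc3ccccc3)c12 | intermediate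
11 | 5-{(1S,2E)-1-[3,4-bis(benzyloxy)-2-hydroxyphenyl]but-2-en-1-yl} flavonol pentabenzyl ether | O=c1c(OCc5ccccc5)c(-c2ccc(OCc5ccccc5)c(OCc5ccccc5)c2)oc2c(OCc5ccccc5)c(OCc5ccccc5)cc([C@H](/C=C/C)c3ccc(OCc5ccccc5)c(OCc5ccccc5)c3O)c12 | intermediate
12 | 5-{(1S,2E)-1-[3,4-bis(benzyloxy)-2-(vinyloxy)phenyl]but-2-en-1-yl} flavonol pentabenzyl ether | O=c1c(OCc5ccccc5)c(-c2ccc(OCc5ccccc5)c(OCc5ccccc5)c2)oc2c(OCc5ccccc5)c(OCc5ccccc5)cc([C@H](/C=C/C)c3ccc(OCc5ccccc5)c(OCc5ccccc5)c3OC=C)c12 | intermediate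
13 | 5-[(4S)-7,8-bis(benzyloxy)-4H-chromen-4-yl] flavonol pentabenzyl ether | O=c1c(OCc5ccccc5)c(-c2ccc(OCc5ccccc5)c(OCc5ccccc5)c2)oc2c(OCc5ccccc5)c(OCc5ccccc5)cc([C@H]3c4ccc(OCc5ccccc5)c(OCc5ccccc5)c4OC=C3)c12 | intermediate
14 | 4-bromo-1,2-bis(benzyloxy)benzene | Brc1ccc(OCc2ccccc2)c(OCc2ccccc2)c1 | starting material
15 | [3,4-bis(benzyloxy)phenyl]lithium | [Li]c1ccc(OCc2ccccc2)c(OCc2ccccc2)c1 | intermediate (not isolated)
16 | [3,4-bis(benzyloxy)phenyl]zinc chloride | Cl[Zn]c1ccc(OCc2ccccc2)c(OCc2ccccc2)c1 | intermediate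
17 | (2S,3R,4S)-2,3-epoxide of 13, epoxide oxygen on the face opposite the flavonol group | O=c1c(OCc5ccccc5)c(-c2ccc(OCc5ccccc5)c(OCc5ccccc5)c2)oc2c(OCc5ccccc5)c(OCc5ccccc5)cc([C@H]3c4ccc(OCc5ccccc5)c(OCc5ccccc5)c4O[C@H]6[C@@H]3O6)c12 | intermediate (not isolated)
18 | 5-{(2R,3R,4S)-7,8-bis(benzyloxy)-2-[3,4-bis(benzyloxy)phenyl]-3-hydroxychroman-4-yl} flavonol pentabenzyl ether | O=c1c(OCc5ccccc5)c(-c2ccc(OCc5ccccc5)c(OCc5ccccc5)c2)oc2c(OCc5ccccc5)c(OCc5ccccc5)cc([C@H]3c4ccc(OCc5ccccc5)c(OCc5ccccc5)c4O[C@H](c4ccc(OCc5ccccc5)c(OCc5ccccc5)c4)[C@@H]3O)c12 | intermediate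
19 | 2-(3,4-dihydroxyphenyl)-5-[(2R,3R,4S)-2-(3,4-dihydroxyphenyl)-3,7,8-trihydroxychroman-4-yl]-3,7,8-trihydroxy-4H-chromen-4-one | O=c1c(O)c(-c2ccc(O)c(O)c2)oc2c(O)c(O)cc([C@H]3c4ccc(O)c(O)c4O[C@H](c4ccc(O)c(O)c4)[C@@H]3O)c12 | target

**Step count.** Total: 12 steps. Longest linear sequence: 9 steps (1, 2, 4, 6, 7, 8, 9, 11, 12).

**Steps most likely to fail**

1. Step 11. Aryl transfer may lose its syn sense: the Lewis-acidic arylzinc chloride can ionise the epoxy acetal to an oxocarbenium ion that is attacked without facial preference, chloride may be transferred in place of aryl, or the epoxide can rearrange by hydride shift before the aryl group arrives. The fallback sets out from phenol 11 and rejoins the route at 18. Phenol 11 is acylated with 3,4-bis(benzyloxy)benzoyl chloride (Et3N, DMAP, CH2Cl2) to give the aryl ester F1. A Takai–Utimoto olefinic ester cyclisation (TiCl4, TMEDA, Zn, PbCl2 cat., CH3CHBr2, THF) closes the same C2–C3 bond and gives the 2-aryl-4H-chromene F2. DMDO epoxidises F2 opposite the C4 substituent to the epoxy ketal F3, which aqueous work-up opens to the α-hydroxy ketone F4 (open form of the hemiketal) with C3 set. Zn(BH4)2 reduces F4 under chelation control to the anti diol F5. Mitsunobu closure (PPh3, DIAD) of the ring-A phenol onto the benzylic carbinol with inversion then gives 18.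

2. Step 9. The ruthenium carbene may be held as an unreactive alkoxycarbene at the vinyl ether, or ruthenium hydride species may move the new double bond into conjugation with the two aryl groups and erase the C4 centre. The fallback sets out from phenol 11 and rejoins at 13, bypassing step 8 as well. Formylation of 11 with acetic formic anhydride and pyridine gives the aryl formate F6. The reduced-titanium ethylidene reagent (TiCl4, TMEDA, Zn, PbCl2 cat., CH3CHBr2, THF, 65 °C) should then effect alkylidene exchange at the propenyl group and intramolecular carbonyl olefination, giving 13 without a ruthenium catalyst.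

3. Step 6. The activated allylic oxyphosphonium may ionise, which leads to attack at the flavonol-bearing terminus (allylic transposition) or to partial racemisation. The fallback sets out from triflate 3 and rejoins at 10. Commercial (S)-but-3-yn-2-ol is converted as in step 3 into the (S)-alkenylboronate F7 and coupled with 3 as in step 4 to the (S)-allylic alcohol F8. Its methyl carbonate F9 (ClCO2Me, pyridine) undergoes O-allylation of phenol 9 catalysed by the zerovalent palladium complex Pd(PPh3)4; this proceeds with net retention (double inversion through the π-allyl complex, attack at the methyl-bearing terminus) and gives 10.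

**Further compounds**

F1 | step 11 | 3,4-bis(benzyloxy)benzoate ester of phenol 11 | O=c1c(OCc5ccccc5)c(-c2ccc(OCc5ccccc5)c(OCc5ccccc5)c2)oc2c(OCc5ccccc5)c(OCc5ccccc5)cc([C@H](/C=C/C)c3ccc(OCc5ccccc5)c(OCc5ccccc5)c3OC(=O)c3ccc(OCc5ccccc5)c(OCc5ccccc5)c3)c12
F2 | step 11 | 5-{(4S)-7,8-bis(benzyloxy)-2-[3,4-bis(benzyloxy)phenyl]-4H-chromen-4-yl} flavonol pentabenzyl ether | O=c1c(OCc5ccccc5)c(-c2ccc(OCc5ccccc5)c(OCc5ccccc5)c2)oc2c(OCc5ccccc5)c(OCc5ccccc5)cc([C@H]3c4ccc(OCc5ccccc5)c(OCc5ccccc5)c4OC(c4ccc(OCc5ccccc5)c(OCc5ccccc5)c4)=C3)c12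
F3 | step 11 | 2,3-epoxide of F2, epoxide oxygen opposite the flavonol group | O=c1c(OCc5ccccc5)c(-c2ccc(OCc5ccccc5)c(OCc5ccccc5)c2)oc2c(OCc5ccccc5)c(OCc5ccccc5)cc([C@H]3c4ccc(OCc5ccccc5)c(OCc5ccccc5)c4O[C@@]6(c4ccc(OCc5ccccc5)c(OCc5ccccc5)c4)[C@@H]3O6)c12
F4 | step 11 | (2R,3S)-1-[3,4-bis(benzyloxy)phenyl]-3-[3,4-bis(benzyloxy)-2-hydroxyphenyl]-2-hydroxy-3-Flv-propan-1-one | O=c1c(OCc5ccccc5)c(-c2ccc(OCc5ccccc5)c(OCc5ccccc5)c2)oc2c(OCc5ccccc5)c(OCc5ccccc5)cc([C@H]([C@@H](O)C(=O)c3ccc(OCc5ccccc5)c(OCc5ccccc5)c3)c3ccc(OCc5ccccc5)c(OCc5ccccc5)c3O)c12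
F5 | step 11 | (1S,2R,3S)-1-[3,4-bis(benzyloxy)phenyl]-3-[3,4-bis(benzyloxy)-2-hydroxyphenyl]-3-Flv-propane-1,2-diol (anti diol) | O=c1c(OCc5ccccc5)c(-c2ccc(OCc5ccccc5)c(OCc5ccccc5)c2)oc2c(OCc5ccccc5)c(OCc5ccccc5)cc([C@H]([C@@H](O)[C@@H](O)c3ccc(OCc5ccccc5)c(OCc5ccccc5)c3)c3ccc(OCc5ccccc5)c(OCc5ccccc5)c3O)c12
F6 | step 9 | formate ester of phenol 11 | O=c1c(OCc5ccccc5)c(-c2ccc(OCc5ccccc5)c(OCc5ccccc5)c2)oc2c(OCc5ccccc5)c(OCc5ccccc5)cc([C@H](/C=C/C)c3ccc(OCc5ccccc5)c(OCc5ccccc5)c3OC=O)c12
F7 | step 6 | (S,E)-4-(4,4,5,5-tetramethyl-1,3,2-dioxaborolan-2-yl)but-3-en-2-ol | C[C@H](O)/C=C/B1OC(C)(C)C(C)(C)O1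
F8 | step 6 | 5-[(1E,3S)-3-hydroxybut-1-en-1-yl] flavonol pentabenzyl ether | O=c1c(OCc5ccccc5)c(-c2ccc(OCc5ccccc5)c(OCc5ccccc5)c2)oc2c(OCc5ccccc5)c(OCc5ccccc5)cc(/C=C/[C@H](C)O)c12
F9 | step 6 | methyl carbonate of F8 | O=c1c(OCc5ccccc5)c(-c2ccc(OCc5ccccc5)c(OCc5ccccc5)c2)oc2c(OCc5ccccc5)c(OCc5ccccc5)cc(/C=C/[C@H](C)OC(=O)OC)c12
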